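**Retrosynthetic overview**
1. The target, methyl (13E)-18-acetoxy-ent-labda-6,8(17),13-trien-15-oate, is traced back through its 6,8(17)-diene (allylic carbonate at C7, allylic oxidation) to the 8(17)-ene 18-alcohol 22.
2. The strategy rests on ring A carrying a quaternary C4 with an equatorial C18H2–O arm and no oxygen at C3, and on ring B carrying the exocyclic C8=C17 methylene. C4–C18–O is therefore drawn back to a 2,2-disubstituted oxirane and C8=C17 to an allylsilane.
3. Key disconnection: C4–C5 and C9–C10, which leads to the acyclic (S)-oxirane trienylsilane 21 with the (E)-enoate side chain already in place.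
4. Compound 21 is grown left to right from geranyl acetate. C4 comes from asymmetric epoxidation and hydride opening, C6–C7 and C11–C12 from acetoacetate dianion alkylations, and C8=C9 and C13=C14 from (Z)-enol phosphates.
5. Ring order: rings A and B close together in step 16 (A by C4–C5, then B by C9–C10 in the same cascade); no other ring is formed.

Key step: step 16

Remark: chain atoms carry the labdane number (C1 to C20) of the atom they become; the asymmetric epoxidation of step 2 is assumed to give material of high enantiomeric purity, to be upgraded if necessary at a crystalline stage.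

**Route**

Step 1
Reactants: 1 geranyl acetate
Product: 2 (2E,6E)-8-hydroxy-3,7-dimethylocta-2,6-dien-1-yl acetate
Conditions: SeO2 (cat.), t-BuOOH, salicylic acid (cat.), CH2Cl2, rt
Reagents that add atoms: tert-butyl hydroperoxide CC(C)(C)OO
Why: Riley allylic oxidation (ene reaction, then [2,3]-sigmatropic shift) should hydroxylate the (E)-methyl group of the electron-rich terminal alkene, while the other alkene is deactivated by its allylic acetate.

Step 2
Reactants: 2 (2E,6E)-8-hydroxy-3,7-dimethylocta-2,6-dien-1-yl acetate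
Product: 3 (2E)-5-[(2R,3R)-3-(hydroxymethyl)-3-methyloxiran-2-yl]-3-methylpent-2-en-1-yl acetate
Conditions: Ti(OiPr)4 (cat.), D-(−)-diisopropyl tartrate (cat.), t-BuOOH, 4 Å molecular sieves, CH2Cl2, −20 °C
Reagents that add atoms: tert-butyl hydroperoxide CC(C)(C)OO
Why: Sharpless asymmetric epoxidation of the (E)-2-methyl allylic alcohol, in which the D-(−)-tartrate complex delivers oxygen to the face that gives the (2R,3R)-epoxy alcohol and so fixes the C4 stereocentre, leaving the alkene without a free allylic hydroxyl untouched.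

Step 3
Reactants: 3 (2E)-5-[(2R,3R)-3-(hydroxymethyl)-3-methyloxiran-2-yl]-3-methylpent-2-en-1-yl acetate
Product: 4 (2E,7S)-3,7-dimethyloct-2-ene-1,7,8-triol
Conditions: LiAlH4, THF, 0 °C to rt
Reagents that add atoms: none
Why: Hydride opening of the 2,3-epoxy alcohol should occur by SN2 attack at the secondary oxirane carbon C3 because C4 is fully substituted, so the tertiary C4–O bond and its configuration are kept, and the acetate is reduced off in the same operation.

Step 4
Reactants: 4 (2E,7S)-3,7-dimethyloct-2-ene-1,7,8-triol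
Product: 5 (2E)-3-methyl-6-[(4S)-2,2,4-trimethyl-1,3-dioxolan-4-yl]hex-2-en-1-ol
Conditions: Me2C(OMe)2, PPTS (cat.), acetone, rt
Reagents that add atoms: 2,2-dimethoxypropane COC(C)(C)OC
Why: Acid-catalysed acetonide formation closes the five-membered dioxolane on the 1,2-diol and leaves the remote allylic alcohol free.

Step 5
Reactants: 5 (2E)-3-methyl-6-[(4S)-2,2,4-trimethyl-1,3-dioxolan-4-yl]hex-2-en-1-ol
Product: 6 (4S)-4-[(4E)-6-bromo-4-methylhex-4-en-1-yl]-2,2,4-trimethyl-1,3-dioxolane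
Conditions: CBr4, PPh3, CH2Cl2, 0 °C
Reagents that add atoms: carbon tetrabromide BrC(Br)(Br)Br
Why: The Appel reaction converts the primary allylic alcohol into the bromide under neutral conditions that spare the acetonide and do not transpose the alkene.

Step 6
Reactants: 6 (4S)-4-[(4E)-6-bromo-4-methylhex-4-en-1-yl]-2,2,4-trimethyl-1,3-dioxolane; 7 methyl acetoacetate
Product: 9 methyl (6E)-7-methyl-3-oxo-10-[(4S)-2,2,4-trimethyl-1,3-dioxolan-4-yl]dec-6-enoate, via methyl acetoacetate sodium lithium dianion 8 (not isolated)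
Conditions: NaH, THF, 0 °C; n-BuLi, 0 °C; then 6, 0 °C; aq. NH4Cl
Reagents that add atoms: none
Why: γ-Alkylation of the β-keto ester dianion by the primary allylic bromide forms C6–C7 and brings in C7, C8, C9 and C11.

Step 7
Reactants: 9 methyl (6E)-7-methyl-3-oxo-10-[(4S)-2,2,4-trimethyl-1,3-dioxolan-4-yl]dec-6-enoate
Product: 10 methyl (2Z,6E)-3-[(diethoxyphosphoryl)oxy]-7-methyl-10-[(4S)-2,2,4-trimethyl-1,3-dioxolan-4-yl]deca-2,6-dienoate
Conditions: NaH, Et2O, 0 °C; ClP(O)(OEt)2
Reagents that add atoms: diethyl chlorophosphate CCOP(=O)(Cl)OCC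
Why: O-Phosphorylation of the chelated sodium enolate should give the (Z)-enol phosphate, which fixes the geometry of the future C8=C9 alkene.

Step 8
Reactants: 10 methyl (2Z,6E)-3-[(diethoxyphosphoryl)oxy]-7-methyl-10-[(4S)-2,2,4-trimethyl-1,3-dioxolan-4-yl]deca-2,6-dienoate; 11 (trimethylsilyl)methylmagnesium chloride
Product: 12 methyl (2Z,6E)-7-methyl-3-[(trimethylsilyl)methyl]-10-[(4S)-2,2,4-trimethyl-1,3-dioxolan-4-yl]deca-2,6-dienoate
Conditions: Ni(acac)2 (cat.), THF, 0 °C to rt
Reagents that add atoms: none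
Why: Nickel-catalysed Kumada coupling of the enol phosphate replaces phosphate by CH2SiMe3 with retention of alkene geometry, so the silylmethyl group ends cis to C11 and C7 trans to it.

Step 9
Reactants: 12 methyl (2Z,6E)-7-methyl-3-[(trimethylsilyl)methyl]-10-[(4S)-2,2,4-trimethyl-1,3-dioxolan-4-yl]deca-2,6-dienoate
Product: 13 (2Z,6E)-7-methyl-3-[(trimethylsilyl)methyl]-10-[(4S)-2,2,4-trimethyl-1,3-dioxolan-4-yl]deca-2,6-dien-1-ol
Conditions: i-Bu2AlH, CH2Cl2, −78 °C
Reagents that add atoms: none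
Why: 1,2-Reduction of the conjugated ester with i-Bu2AlH gives the allylic alcohol without touching the allylsilane or the acetonide.

Step 10
Reactants: 13 (2Z,6E)-7-methyl-3-[(trimethylsilyl)methyl]-10-[(4S)-2,2,4-trimethyl-1,3-dioxolan-4-yl]deca-2,6-dien-1-ol
Product: 14 (4S)-4-[(4E,8Z)-10-bromo-4-methyl-8-[(trimethylsilyl)methyl]deca-4,8-dien-1-yl]-2,2,4-trimethyl-1,3-dioxolane
Conditions: CBr4, PPh3, 2,6-lutidine, CH2Cl2, −20 °C; used at once
Reagents that add atoms: carbon tetrabromide BrC(Br)(Br)Br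
Why: The buffered Appel reaction gives the primary allylic bromide without acid that could protodesilylate the allylsilane.

Step 11
Reactants: 14 (4S)-4-[(4E,8Z)-10-bromo-4-methyl-8-[(trimethylsilyl)methyl]deca-4,8-dien-1-yl]-2,2,4-trimethyl-1,3-dioxolane; 7 methyl acetoacetate
Product: 16 methyl (6Z,10E)-11-methyl-3-oxo-7-[(trimethylsilyl)methyl]-14-[(4S)-2,2,4-trimethyl-1,3-dioxolan-4-yl]tetradeca-6,10-dienoate, via methyl acetoacetate dilithium dianion 15 (not isolated)
Conditions: LDA (2.1 equiv), THF, 0 °C; then 14, −20 to 0 °C; aq. NH4Cl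
Reagents that add atoms: none
Why: A second γ-alkylation of the β-keto ester, here through the dilithium dianion made with two equivalents of LDA, forms C11–C12 and delivers C12 to C15 (dianion alkylation of a β-keto ester by a primary allylic bromide).

Step 12
Reactants: 16 methyl (6Z,10E)-11-methyl-3-oxo-7-[(trimethylsilyl)methyl]-14-[(4S)-2,2,4-trimethyl-1,3-dioxolan-4-yl]tetradeca-6,10-dienoate
Product: 17 methyl (2Z,6Z,10E)-3-[(diethoxyphosphoryl)oxy]-11-methyl-7-[(trimethylsilyl)methyl]-14-[(4S)-2,2,4-trimethyl-1,3-dioxolan-4-yl]tetradeca-2,6,10-trienoate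
Conditions: NaH, Et2O, 0 °C; ClP(O)(OEt)2
Reagents that add atoms: diethyl chlorophosphate CCOP(=O)(Cl)OCC
Why: As in step 7, O-phosphorylation of the chelated sodium enolate should give the (Z)-enol phosphate at C13.

Step 13
Reactants: 17 methyl (2Z,6Z,10E)-3-[(diethoxyphosphoryl)oxy]-11-methyl-7-[(trimethylsilyl)methyl]-14-[(4S)-2,2,4-trimethyl-1,3-dioxolan-4-yl]tetradeca-2,6,10-trienoate
Product: 18 methyl (2E,6Z,10E)-3,11-dimethyl-7-[(trimethylsilyl)methyl]-14-[(4S)-2,2,4-trimethyl-1,3-dioxolan-4-yl]tetradeca-2,6,10-trienoate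
Conditions: Me2CuLi (from MeLi and CuI), Et2O, −78 to −45 °C
Reagents that add atoms: lithium dimethylcuprate [Li+].C[Cu-]C
Why: Cuprate coupling with the enol phosphate replaces phosphate by methyl with retention, so the new methyl is cis to the ester and the (E)-3-methyl enoate results.

Step 14
Reactants: 18 methyl (2E,6Z,10E)-3,11-dimethyl-7-[(trimethylsilyl)methyl]-14-[(4S)-2,2,4-trimethyl-1,3-dioxolan-4-yl]tetradeca-2,6,10-trienoate
Product: 19 methyl (2E,6Z,10E,15S)-15,16-dihydroxy-3,11,15-trimethyl-7-[(trimethylsilyl)methyl]hexadeca-2,6,10-trienoate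
Conditions: PPTS, MeOH, rt
Reagents that add atoms: none
Why: Mild acid-catalysed transketalisation in methanol releases the 1,2-diol under conditions too weakly acidic to protodesilylate the allylsilane.

Step 15
Reactants: 19 methyl (2E,6Z,10E,15S)-15,16-dihydroxy-3,11,15-trimethyl-7-[(trimethylsilyl)methyl]hexadeca-2,6,10-trienoate
Product: 21 methyl (2E,6Z,10E)-3,11-dimethyl-14-[(2S)-2-methyloxiran-2-yl]-7-[(trimethylsilyl)methyl]tetradeca-2,6,10-trienoate, via primary monotosylate 20 (not isolated)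
Conditions: NaH, N-tosylimidazole, THF, 0 °C to rt
Reagents that add atoms: none
Why: The primary alkoxide is sulfonylated selectively and the tertiary alkoxide then closes the oxirane by intramolecular Williamson displacement at C18, so the C4–O bond is not broken and C4 stays (S).

Step 16
Reactants: 21 methyl (2E,6Z,10E)-3,11-dimethyl-14-[(2S)-2-methyloxiran-2-yl]-7-[(trimethylsilyl)methyl]tetradeca-2,6,10-trienoate
Product: 22 methyl (13E)-18-hydroxy-ent-labda-8(17),13-dien-15-oate (4S,5S,9R,10S)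
Conditions: MeAlCl2 (3 equiv), CH2Cl2, −78 °C; aq. NaHCO3
Reagents that add atoms: none
Why: MeAlCl2 activates the oxirane, the C5=C10 alkene opens the tertiary C4–O bond from the rear (inversion at C4), C9 of the allylsilane traps the C10 cation and the β-silyl cation at C8 loses the silyl group to leave the C8=C17 methylene; the closest known reaction type is the epoxide-initiated, allylsilane-terminated cation–olefin polycyclisation, including its 2,2-disubstituted oxirane variant with this Lewis acid. Ring A closes 6-endo by C4–C5 and ring B closes 6-endo by C9–C10, both through chair-like folds. C4 is set by the (S)-oxirane through backside attack, C5 and C10 by anti addition across the (E)-C5=C10 alkene (trans ring fusion), and C9 by the C8=C9 geometry, which puts C11 equatorial and H9 anti to the C10 methyl. The step needs regioselective cleavage at C4, secured by the tertiary centre, and the ring-A chair that holds the aluminium-bound C18H2–O arm equatorial with the C4 methyl axial; only the greater bulk of the metal-bearing arm favours this fold, so it is the least secured point of the step. The enoate is too electron-poor to act as a nucleophile and only binds one equivalent of the Lewis acid, hence the excess.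

Step 17
Reactants: 22 methyl (13E)-18-hydroxy-ent-labda-8(17),13-dien-15-oate
Product: 23 methyl (13E)-18-acetoxy-ent-labda-8(17),13-dien-15-oate (4S,5S,9R,10S)
Conditions: Ac2O, pyridine, DMAP (cat.), CH2Cl2, rt
Reagents that add atoms: acetic anhydride CC(=O)OC(C)=O
Why: Acylation of the primary alcohol under nucleophilic catalysis gives the acetate without affecting the alkenes or the methyl ester.

Step 18
Reactants: 23 methyl (13E)-18-acetoxy-ent-labda-8(17),13-dien-15-oate
Product: 24 methyl (13E)-18-acetoxy-7-hydroxy-ent-labda-8(17),13-dien-15-oate (7S; hydroxyl axial and anti to the C10 methyl)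
Conditions: SeO2 (cat.), t-BuOOH, CH2Cl2, rt
Reagents that add atoms: tert-butyl hydroperoxide CC(C)(C)OO
Why: Riley oxidation of the exocyclic 1,1-disubstituted alkene (ene reaction at C17, then [2,3]-shift) should place the hydroxyl at C7 on the axial face opposite the C10 methyl and return the alkene to C8=C17, while the electron-poor side-chain alkene reacts far more slowly.

Step 19
Reactants: 24 methyl (13E)-18-acetoxy-7-hydroxy-ent-labda-8(17),13-dien-15-oate
Product: 25 methyl (13E)-18-acetoxy-7-(methoxycarbonyloxy)-ent-labda-8(17),13-dien-15-oate (7S)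
Conditions: ClCO2Me, pyridine, DMAP (cat.), CH2Cl2, 0 °C
Reagents that add atoms: methyl chloroformate COC(=O)Cl
Why: Acylation of the secondary allylic alcohol with the chloroformate gives the allylic carbonate with retention at C7, a leaving group suited to palladium.

Step 20
Reactants: 25 methyl (13E)-18-acetoxy-7-(methoxycarbonyloxy)-ent-labda-8(17),13-dien-15-oate
Product: 26 methyl (13E)-18-acetoxy-ent-labda-6,8(17),13-trien-15-oate (4S,5S,9R,10S)
Conditions: Pd(PPh3)4 (cat.), 1,4-dioxane, reflux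
Reagents that add atoms: none
Why: Zerovalent palladium ionises the axial allylic carbonate with loss of CO2 to the C7–C8–C17 allyl complex, and syn β-hydride elimination of the axial hydrogen on C6, the only carbon next to a terminus of the allyl unit that carries hydrogen, should give the conjugated 6,8(17)-diene (Tsuji-type diene formation from an allylic carbonate).

**Compound list**
1 | geranyl acetate | CC(C)=CCC/C(C)=C/COC(C)=O | starting material
2 | (2E,6E)-8-hydroxy-3,7-dimethylocta-2,6-dien-1-yl acetate | OC/C(C)=C/CC/C(C)=C/COC(C)=O | intermediate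
3 | (2E)-5-[(2R,3R)-3-(hydroxymethyl)-3-methyloxiran-2-yl]-3-methylpent-2-en-1-yl acetate | OC[C@@]1(C)O[C@@H]1CC/C(C)=C/COC(C)=O | intermediate
4 | (2E,7S)-3,7-dimethyloct-2-ene-1,7,8-triol | OC[C@@](C)(O)CCC/C(C)=C/CO | intermediate
5 | (2E)-3-methyl-6-[(4S)-2,2,4-trimethyl-1,3-dioxolan-4-yl]hex-2-en-1-ol | CC1(C)OC[C@@](C)(O1)CCC/C(C)=C/CO | intermediate
6 | (4S)-4-[(4E)-6-bromo-4-methylhex-4-en-1-yl]-2,2,4-trimethyl-1,3-dioxolane | CC1(C)OC[C@@](C)(O1)CCC/C(C)=C/CBr | intermediate
7 | methyl acetoacetate | CC(=O)CC(=O)OC | starting material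
8 | methyl acetoacetate sodium lithium dianion | [Na+].[Li+].[CH2-]C(=O)[CH-]C(=O)OC | intermediate
9 | methyl (6E)-7-methyl-3-oxo-10-[(4S)-2,2,4-trimethyl-1,3-dioxolan-4-yl]dec-6-enoate | CC1(C)OC[C@@](C)(O1)CCC/C(C)=C/CCC(=O)CC(=O)OC | intermediate
10 | methyl (2Z,6E)-3-[(diethoxyphosphoryl)oxy]-7-methyl-10-[(4S)-2,2,4-trimethyl-1,3-dioxolan-4-yl]deca-2,6-dienoate | CC1(C)OC[C@@](C)(O1)CCC/C(C)=C/CC/C(OP(=O)(OCC)OCC)=C/C(=O)OC | intermediate
11 | (trimethylsilyl)methylmagnesium chloride | C[Si](C)(C)C[Mg]Cl | starting material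
12 | methyl (2Z,6E)-7-methyl-3-[(trimethylsilyl)methyl]-10-[(4S)-2,2,4-trimethyl-1,3-dioxolan-4-yl]deca-2,6-dienoate | CC1(C)OC[C@@](C)(O1)CCC/C(C)=C/CC/C(C[Si](C)(C)C)=C/C(=O)OC | intermediate
13 | (2Z,6E)-7-methyl-3-[(trimethylsilyl)methyl]-10-[(4S)-2,2,4-trimethyl-1,3-dioxolan-4-yl]deca-2,6-dien-1-ol | CC1(C)OC[C@@](C)(O1)CCC/C(C)=C/CC/C(C[Si](C)(C)C)=C/CO | intermediate
14 | (4S)-4-[(4E,8Z)-10-bromo-4-methyl-8-[(trimethylsilyl)methyl]deca-4,8-dien-1-yl]-2,2,4-trimethyl-1,3-dioxolane | CC1(C)OC[C@@](C)(O1)CCC/C(C)=C/CC/C(C[Si](C)(C)C)=C/CBr | intermediate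
15 | methyl acetoacetate dilithium dianion | [Li+].[Li+].[CH2-]C(=O)[CH-]C(=O)OC | intermediate
16 | methyl (6Z,10E)-11-methyl-3-oxo-7-[(trimethylsilyl)methyl]-14-[(4S)-2,2,4-trimethyl-1,3-dioxolan-4-yl]tetradeca-6,10-dienoate | CC1(C)OC[C@@](C)(O1)CCC/C(C)=C/CC/C(C[Si](C)(C)C)=C/CCC(=O)CC(=O)OC | intermediate
17 | methyl (2Z,6Z,10E)-3-[(diethoxyphosphoryl)oxy]-11-methyl-7-[(trimethylsilyl)methyl]-14-[(4S)-2,2,4-trimethyl-1,3-dioxolan-4-yl]tetradeca-2,6,10-trienoate | CC1(C)OC[C@@](C)(O1)CCC/C(C)=C/CC/C(C[Si](C)(C)C)=C/CC/C(OP(=O)(OCC)OCC)=C/C(=O)OC | intermediate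
18 | methyl (2E,6Z,10E)-3,11-dimethyl-7-[(trimethylsilyl)methyl]-14-[(4S)-2,2,4-trimethyl-1,3-dioxolan-4-yl]tetradeca-2,6,10-trienoate | CC1(C)OC[C@@](C)(O1)CCC/C(C)=C/CC/C(C[Si](C)(C)C)=C/CC/C(C)=C/C(=O)OC | intermediate
19 | methyl (2E,6Z,10E,15S)-15,16-dihydroxy-3,11,15-trimethyl-7-[(trimethylsilyl)methyl]hexadeca-2,6,10-trienoate | OC[C@@](C)(O)CCC/C(C)=C/CC/C(C[Si](C)(C)C)=C/CC/C(C)=C/C(=O)OC | intermediate
20 | methyl (2E,6Z,10E,15S)-15-hydroxy-3,11,15-trimethyl-16-(tosyloxy)-7-[(trimethylsilyl)methyl]hexadeca-2,6,10-trienoate | Cc1ccc(cc1)S(=O)(=O)OC[C@@](C)(O)CCC/C(C)=C/CC/C(C[Si](C)(C)C)=C/CC/C(C)=C/C(=O)OC | intermediate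
21 | methyl (2E,6Z,10E)-3,11-dimethyl-14-[(2S)-2-methyloxiran-2-yl]-7-[(trimethylsilyl)methyl]tetradeca-2,6,10-trienoate | C1O[C@@]1(C)CCC/C(C)=C/CC/C(C[Si](C)(C)C)=C/CC/C(C)=C/C(=O)OC | intermediate
22 | methyl (13E)-18-hydroxy-ent-labda-8(17),13-dien-15-oate (4S,5S,9R,10S) | C=C1CC[C@@H]2[C@@](C)(CO)CCC[C@@]2(C)[C@@H]1CC/C(C)=C/C(=O)OC | intermediate
23 | methyl (13E)-18-acetoxy-ent-labda-8(17),13-dien-15-oate (4S,5S,9R,10S) | C=C1CC[C@@H]2[C@@](C)(COC(C)=O)CCC[C@@]2(C)[C@@H]1CC/C(C)=C/C(=O)OC | intermediate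
24 | methyl (13E)-18-acetoxy-7-hydroxy-ent-labda-8(17),13-dien-15-oate (7S, hydroxyl axial and anti to the C10 methyl) | C=C1[C@@H](O)C[C@@H]2[C@@](C)(COC(C)=O)CCC[C@@]2(C)[C@@H]1CC/C(C)=C/C(=O)OC | intermediate
25 | methyl (13E)-18-acetoxy-7-(methoxycarbonyloxy)-ent-labda-8(17),13-dien-15-oate (7S) | C=C1[C@@H](OC(=O)OC)C[C@@H]2[C@@](C)(COC(C)=O)CCC[C@@]2(C)[C@@H]1CC/C(C)=C/C(=O)OC | intermediate
26 | methyl (13E)-18-acetoxy-ent-labda-6,8(17),13-trien-15-oate (4S,5S,9R,10S) | C=C1C=C[C@@H]2[C@@](C)(COC(C)=O)CCC[C@@]2(C)[C@@H]1CC/C(C)=C/C(=O)OC | target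

**Count and risks**
Total step count: 20. Longest linear sequence: 20 steps (1 to 26); 7 and 11 enter in line.

Steps most likely to fail:

1. Step 16. Ring A may fold the other way. The oxirane methylene is tied back by the three-membered ring during rear-side opening and may take the axial site beside the C10 methyl more easily than the C4 methyl does. The chain would then add to the other alkene face, so that the C18/C19 roles and the sense of the ring fusion are inverted. A 1,2-hydride shift from C18 to C4 and chloride capture at C4 would lower the yield further.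
 Fallback: sets out from epoxy alcohol 3 and comes back at alcohol 22. The oxirane is kept at C3–C4 and the hydroxyl is silylated (TBDPSCl, imidazole) to the silyl ether acetate F1. Methanolysis (K2CO3, MeOH) gives the epoxy allylic alcohol F2 and the Appel reaction gives the epoxy allylic bromide F3. The chain is then grown as in steps 6 to 13, at or below 0 °C for the sake of the oxirane: dianion 8 gives the β-keto ester F4, phosphorylation the enol phosphate F5, nickel-catalysed coupling with 11 the allylsilane ester F6, i-Bu2AlH the allylic alcohol F7, the Appel reaction the bromide F8, dianion 15 the β-keto ester F9, phosphorylation the enol phosphate F10 and Me2CuLi the 3,4-epoxy trienoate F11. MeAlCl2 should close rings A and B as in the known oxidosqualene-type mode. Here the oxirane carbon C3 is a ring member, so the fold is fixed by geometry: the C4 substituent trans to the chain (C18H2OSi) becomes equatorial, the cis methyl axial and the C3 hydroxyl equatorial, giving the 3-hydroxy silyl ether F12. Barton–McCombie deoxygenation through the imidazolyl thiocarbonate F13 (1,1'-thiocarbonyldiimidazole, then n-Bu3SnH and AIBN) gives the 3-deoxy silyl ether F14, and n-Bu4NF releases 22.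

2. Step 18. The oxidation may run on to the enone, or hydrogen may be abstracted at C9 or at the allylic positions of the side chain instead of C7.
 Fallback: sets out from acetate 23 and comes back at target 26. A Schenck ene reaction (O2, light, tetraphenylporphyrin, CH2Cl2) should move the alkene to C7=C8 and put oxygen on C17, giving the allylic hydroperoxide F15. PPh3 reduces it to the primary allylic alcohol F16 and ClCO2Me gives the allylic carbonate F17. Pd(PPh3)4 ionises F17 to the same C7–C8–C17 allyl complex as in step 20, and β-hydride loss from C6 gives 26.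

3. Step 20. The allyl complex may be recaptured by methoxide to give an allyl methyl ether, or the hindered axial carbonate may ionise sluggishly.
 Fallback: sets out from allylic alcohol 24 and comes back at 26. Dehydration with Martin sulfurane, Ph2S[OC(CF3)2Ph]2, in benzene at rt should give the diene directly by E2 elimination, since the axial C7 oxygen and the axial C6 hydrogen are antiperiplanar; neither palladium nor carbonate 25 is needed.

Further compounds
F1 | step 16 | (2E)-5-[(2R,3R)-3-(tert-butyldiphenylsilyloxymethyl)-3-methyloxiran-2-yl]-3-methylpent-2-en-1-yl acetate | CC(C)(C)[Si](c1ccccc1)(c1ccccc1)OC[C@@]1(C)O[C@@H]1CC/C(C)=C/COC(C)=O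
F2 | step 16 | (2E)-5-[(2R,3R)-3-(tert-butyldiphenylsilyloxymethyl)-3-methyloxiran-2-yl]-3-methylpent-2-en-1-ol | CC(C)(C)[Si](c1ccccc1)(c1ccccc1)OC[C@@]1(C)O[C@@H]1CC/C(C)=C/CO
F3 | step 16 | (2E)-1-bromo-5-[(2R,3R)-3-(tert-butyldiphenylsilyloxymethyl)-3-methyloxiran-2-yl]-3-methylpent-2-ene | CC(C)(C)[Si](c1ccccc1)(c1ccccc1)OC[C@@]1(C)O[C@@H]1CC/C(C)=C/CBr
F4 | step 16 | methyl (6E)-9-[(2R,3R)-3-(tert-butyldiphenylsilyloxymethyl)-3-methyloxiran-2-yl]-7-methyl-3-oxonon-6-enoate | CC(C)(C)[Si](c1ccccc1)(c1ccccc1)OC[C@@]1(C)O[C@@H]1CC/C(C)=C/CCC(=O)CC(=O)OC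
F5 | step 16 | methyl (2Z,6E)-9-[(2R,3R)-3-(tert-butyldiphenylsilyloxymethyl)-3-methyloxiran-2-yl]-3-[(diethoxyphosphoryl)oxy]-7-methylnona-2,6-dienoate | CC(C)(C)[Si](c1ccccc1)(c1ccccc1)OC[C@@]1(C)O[C@@H]1CC/C(C)=C/CC/C(OP(=O)(OCC)OCC)=C/C(=O)OC
F6 | step 16 | methyl (2Z,6E)-9-[(2R,3R)-3-(tert-butyldiphenylsilyloxymethyl)-3-methyloxiran-2-yl]-7-methyl-3-[(trimethylsilyl)methyl]nona-2,6-dienoate | CC(C)(C)[Si](c1ccccc1)(c1ccccc1)OC[C@@]1(C)O[C@@H]1CC/C(C)=C/CC/C(C[Si](C)(C)C)=C/C(=O)OC
F7 | step 16 | (2Z,6E)-9-[(2R,3R)-3-(tert-butyldiphenylsilyloxymethyl)-3-methyloxiran-2-yl]-7-methyl-3-[(trimethylsilyl)methyl]nona-2,6-dien-1-ol | CC(C)(C)[Si](c1ccccc1)(c1ccccc1)OC[C@@]1(C)O[C@@H]1CC/C(C)=C/CC/C(C[Si](C)(C)C)=C/CO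
F8 | step 16 | (2Z,6E)-1-bromo-9-[(2R,3R)-3-(tert-butyldiphenylsilyloxymethyl)-3-methyloxiran-2-yl]-7-methyl-3-[(trimethylsilyl)methyl]nona-2,6-diene | CC(C)(C)[Si](c1ccccc1)(c1ccccc1)OC[C@@]1(C)O[C@@H]1CC/C(C)=C/CC/C(C[Si](C)(C)C)=C/CBr
F9 | step 16 | methyl (6Z,10E)-13-[(2R,3R)-3-(tert-butyldiphenylsilyloxymethyl)-3-methyloxiran-2-yl]-11-methyl-3-oxo-7-[(trimethylsilyl)methyl]trideca-6,10-dienoate | CC(C)(C)[Si](c1ccccc1)(c1ccccc1)OC[C@@]1(C)O[C@@H]1CC/C(C)=C/CC/C(C[Si](C)(C)C)=C/CCC(=O)CC(=O)OC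
F10 | step 16 | methyl (2Z,6Z,10E)-13-[(2R,3R)-3-(tert-butyldiphenylsilyloxymethyl)-3-methyloxiran-2-yl]-3-[(diethoxyphosphoryl)oxy]-11-methyl-7-[(trimethylsilyl)methyl]trideca-2,6,10-trienoate | CC(C)(C)[Si](c1ccccc1)(c1ccccc1)OC[C@@]1(C)O[C@@H]1CC/C(C)=C/CC/C(C[Si](C)(C)C)=C/CC/C(OP(=O)(OCC)OCC)=C/C(=O)OC
F11 | step 16 | methyl (2E,6Z,10E)-13-[(2R,3R)-3-(tert-butyldiphenylsilyloxymethyl)-3-methyloxiran-2-yl]-3,11-dimethyl-7-[(trimethylsilyl)methyl]trideca-2,6,10-trienoate | CC(C)(C)[Si](c1ccccc1)(c1ccccc1)OC[C@@]1(C)O[C@@H]1CC/C(C)=C/CC/C(C[Si](C)(C)C)=C/CC/C(C)=C/C(=O)OC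
F12 | step 16 | methyl (13E)-18-(tert-butyldiphenylsilyloxy)-3-hydroxy-ent-labda-8(17),13-dien-15-oate (3-hydroxyl equatorial) | C=C1CC[C@@H]2[C@@](C)(CO[Si](c3ccccc3)(c3ccccc3)C(C)(C)C)[C@H](O)CC[C@@]2(C)[C@@H]1CC/C(C)=C/C(=O)OC
F13 | step 16 | methyl (13E)-18-(tert-butyldiphenylsilyloxy)-3-(imidazol-1-ylcarbonothioyloxy)-ent-labda-8(17),13-dien-15-oate | C=C1CC[C@@H]2[C@@](C)(CO[Si](c3ccccc3)(c3ccccc3)C(C)(C)C)[C@H](OC(=S)n3ccnc3)CC[C@@]2(C)[C@@H]1CC/C(C)=C/C(=O)OC
F14 | step 16 | methyl (13E)-18-(tert-butyldiphenylsilyloxy)-ent-labda-8(17),13-dien-15-oate | C=C1CC[C@@H]2[C@@](C)(CO[Si](c3ccccc3)(c3ccccc3)C(C)(C)C)CCC[C@@]2(C)[C@@H]1CC/C(C)=C/C(=O)OC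
F15 | step 18 | methyl (13E)-18-acetoxy-17-hydroperoxy-ent-labda-7,13-dien-15-oate | OOCC1=CC[C@@H]2[C@@](C)(COC(C)=O)CCC[C@@]2(C)[C@@H]1CC/C(C)=C/C(=O)OC
F16 | step 18 | methyl (13E)-18-acetoxy-17-hydroxy-ent-labda-7,13-dien-15-oate | OCC1=CC[C@@H]2[C@@](C)(COC(C)=O)CCC[C@@]2(C)[C@@H]1CC/C(C)=C/C(=O)OC
F17 | step 18 | methyl (13E)-18-acetoxy-17-(methoxycarbonyloxy)-ent-labda-7,13-dien-15-oate | COC(=O)OCC1=CC[C@@H]2[C@@](C)(COC(C)=O)CCC[C@@]2(C)[C@@H]1CC/C(C)=C/C(=O)OC
F0 | step 20 | none | none
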